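Ring A (C1 ether carbon, C2 pentyl, C4–OH, C6–OH) and ring B (C1′ ether carbon, C6′ ester) are read as a methanolysed depsidone: the C6 hydroxyl and the C6′ methyl ester are the two ends of a seven-membered lactone. The route rests on disconnecting the C6–O bond of that lactone, so the diaryl ether needs only the C4 hydroxyl on ring A. In one operation, anodic dearomatisation ties the C6′ carboxylate to C1 as a spiro lactone and acid shifts the acyloxy group to C6, creating the third ring A oxygen and the lactone ring. The precursor is 2-(4-hydroxy-2-pentylphenoxy)-4-methoxy-6-pentanoylbenzoic acid.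

Key step: step 10

Remark: the target has no stereocentre, so no configuration has to be set or kept.
Remark: 2-acylbenzoic acids equilibrate with their 3-hydroxyphthalide ring tautomers; the keto acids of steps 8 and 9 are drawn open-chain, and the base in step 10 holds the open carboxylate.

**Step 1**
Reactants: 1 1-(benzyloxy)-3-bromobenzene; 2 pentylmagnesium bromide
Product: 3 1-(benzyloxy)-3-pentylbenzene
Conditions: NiCl2(dppp) (2 mol %), THF–Et2O, 0 °C → reflux
Reagents that add atoms: none
Why: Kumada–Corriu coupling, in which Ni(0)/dppp inserts into the aryl C–Br bond and the chelating phosphine makes reductive elimination of the n-alkyl group faster than β-hydride elimination, while the benzyl ether is inert.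

**Step 2**
Reactants: 3 1-(benzyloxy)-3-pentylbenzene
Product: 4 4-(benzyloxy)-1-iodo-2-pentylbenzene
Conditions: NIS, TFA (cat.), MeCN, rt, dark
Reagents that add atoms: N-iodosuccinimide, O=C1CCC(=O)N1I
Why: Electrophilic aromatic iodination, in which acid-activated NIS should attack para to the benzyloxy group (the most activated site, ortho to the pentyl chain), as is usual for 3-alkylphenyl ethers.

**Step 3**
Reactants: 4 4-(benzyloxy)-1-iodo-2-pentylbenzene
Product: 6 [4-(benzyloxy)-2-pentylphenyl](2,4,6-trimethoxyphenyl)iodonium tosylate, via hydroxy(tosyloxy)iodoarene 5 (not isolated)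
Conditions: mCPBA, TsOH·H2O, MeCN, 40 °C; then 1,3,5-trimethoxybenzene, rt
Reagents that add atoms: p-toluenesulfonic acid monohydrate, Cc1ccc(cc1)S(=O)(=O)O.O; 1,3,5-trimethoxybenzene, COc1cc(OC)cc(OC)c1; mCPBA, OOC(=O)c1cccc(Cl)c1 (its oxygen is carried only by 5)
Why: One-pot diaryliodonium synthesis, in which the aryl iodide is oxidised to the iodine(III) tosylate 5 and this electrophile substitutes the very electron-rich trimethoxybenzene, chosen as a partner that is not transferred later.

**Step 4**
Reactants: 7 1-bromo-3,5-dimethoxybenzene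
Product: 9 2-bromo-4,6-dimethoxybenzaldehyde, via aryl iminium dichlorophosphate 8 (not isolated)
Conditions: POCl3, DMF, 0 → 90 °C; then ice-water
Reagents that add atoms: N,N-dimethylformamide, CN(C)C=O (formyl carbon); water, O (carbonyl oxygen, on hydrolysis of 8); phosphoryl chloride, O=P(Cl)(Cl)Cl (only the counter-ion of 8)
Why: Vilsmeier–Haack formylation, in which the chloroiminium ion should attack the position ortho to bromine (para to one methoxy, ortho to the other) in preference to the more crowded position between the two methoxy groups, any regioisomer being removed by crystallisation.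

**Step 5**
Reactants: 9 2-bromo-4,6-dimethoxybenzaldehyde
Product: 10 2-bromo-6-hydroxy-4-methoxybenzaldehyde
Conditions: BCl3, CH2Cl2, −78 → 0 °C; then H2O
Reagents that add atoms: none
Why: Chelation-controlled ether cleavage, in which BCl3 binds the aldehyde oxygen and the ortho methoxy oxygen in a six-membered chelate so that chloride removes only that methyl group and the para methoxy group stays.

**Step 6**
Reactants: 10 2-bromo-6-hydroxy-4-methoxybenzaldehyde; 6 [4-(benzyloxy)-2-pentylphenyl](2,4,6-trimethoxyphenyl)iodonium tosylate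
Product: 11 2-[4-(benzyloxy)-2-pentylphenoxy]-6-bromo-4-methoxybenzaldehyde
Conditions: K2CO3, MeCN, 50 °C
Reagents that add atoms: none
Why: Metal-free O-arylation with a diaryliodonium salt, in which the phenoxide binds iodine and ligand coupling transfers the less electron-rich, ortho-substituted benzyloxy-pentylphenyl group, while the aryl bromide and the non-enolisable aldehyde are inert to carbonate.

**Step 7**
Reactants: 11 2-[4-(benzyloxy)-2-pentylphenoxy]-6-bromo-4-methoxybenzaldehyde
Product: 12 2-[4-(benzyloxy)-2-pentylphenoxy]-6-bromo-4-methoxybenzoic acid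
Conditions: NaClO2, NaH2PO4, 2-methyl-2-butene, t-BuOH–THF–H2O, 0 °C → rt
Reagents that add atoms: sodium chlorite, [Na+].[O-]Cl=O
Why: Pinnick oxidation, in which chlorous acid converts the hindered aldehyde into the acid without touching the aryl bromide or benzyl ether, and the alkene traps hypochlorous acid before it can chlorinate the electron-rich ring A.

**Step 8**
Reactants: 12 2-[4-(benzyloxy)-2-pentylphenoxy]-6-bromo-4-methoxybenzoic acid; 13 N-methoxy-N-methylpentanamide
Product: 15 2-[4-(benzyloxy)-2-pentylphenoxy]-4-methoxy-6-pentanoylbenzoic acid, via dilithiated benzoate 14 (not isolated)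
Conditions: n-BuLi (2.2 equiv), THF, −78 °C; then 13, −78 → 0 °C; then 1 M HCl
Reagents that add atoms: n-butyllithium, [Li]CCCC (its lithium is carried only by 14)
Why: Parham-type bromine–lithium exchange on a lithium 2-bromobenzoate followed by Weinreb ketone synthesis, in which the first equivalent of n-BuLi forms the carboxylate, the second gives aryllithium 14 at −78 °C, and the chelated tetrahedral adduct releases the ketone only on acidic work-up, so over-addition is excluded.

**Step 9**
Reactants: 15 2-[4-(benzyloxy)-2-pentylphenoxy]-4-methoxy-6-pentanoylbenzoic acid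
Product: 16 2-(4-hydroxy-2-pentylphenoxy)-4-methoxy-6-pentanoylbenzoic acid
Conditions: H2 (1 atm), 10% Pd/C, EtOAc, rt
Reagents that add atoms: none
Why: Hydrogenolysis of the aryl benzyl ether over Pd/C in neutral ethyl acetate is much faster than reduction of the hindered aryl ketone, so the reaction is stopped after one equivalent of hydrogen is taken up.

**Step 10**
Reactants: 16 2-(4-hydroxy-2-pentylphenoxy)-4-methoxy-6-pentanoylbenzoic acid
Product: 18 8-hydroxy-3-methoxy-1-pentanoyl-6-pentyl-11H-dibenzo[b,e][1,4]dioxepin-11-one, via racemic spiro quinone monoketal lactone 17 (not isolated)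
Conditions: graphite anode, Pt cathode, undivided cell, constant current (2.2 F/mol), n-Bu4NBF4, 2,6-lutidine (2 equiv), MeCN–HFIP, 0 °C; then current off, TFA (excess), 0 °C → rt
Reagents that add atoms: none
Why: Proposed new method: two-electron anodic oxidation of the C4 phenol of 16 should give a phenoxonium ion with its charge at C1 (para to the oxygen and stabilised by the aryloxy group), and the C6′ carboxylate captures it there by 6-exo-trig attack to close the six-membered ring of spiro quinone monoketal 17, whose spiro carbon is a stereocentre formed racemic and erased again. After the current is switched off, TFA protonates the dienone, the lactone carbonyl oxygen bridges to the neighbouring β-carbon C6 as a five-membered dioxolan-2-ylium ion (5-exo-trig), the C1–O acyl bond breaks and loss of H6 rearomatises ring A, so the seven-membered lactone of 18 is closed by one-atom ring expansion (a 1,2-acyloxy shift) and not by direct cyclisation. The closest known reaction types are anodic or iodine(III) oxidative spirolactonisation of para-substituted phenols, anodic formation of quinone monoketals from hydroquinone monoethers, and the acid-induced 1,2-acyloxy shift of quinol esters; their combination on a 4-aryloxyphenol is what is new. Ipso capture at C1 is secured by the para hydroxyl and by the tether, which reaches no other ring A carbon through a six-membered ring. Migration to C6 and not C2 is secured because C2 carries the pentyl group, so a C2 adduct cannot lose a proton and reverts, whereas the C6 adduct aromatises irreversibly. Over-oxidation of the product phenol is avoided by adding acid only after electrolysis, and lutidine keeps 16 as the open carboxylate and the medium non-acidic while 17 forms.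

**Step 11**
Reactants: 18 8-hydroxy-3-methoxy-1-pentanoyl-6-pentyl-11H-dibenzo[b,e][1,4]dioxepin-11-one
Product: 19 methyl 2-(2,4-dihydroxy-6-pentylphenoxy)-4-methoxy-6-pentanoylbenzoate
Conditions: NaOMe (3 equiv), MeOH–THF, 0 °C; then 1 M HCl
Reagents that add atoms: sodium methoxide, [Na+].[O-]C
Why: Base-mediated methanolysis (transesterification) of an aryl ester, in which methoxide adds to the lactone carbonyl and expels the ring A C6 phenoxide, a far better leaving group than methoxide, so the ring B methyl ester and the free C6 hydroxyl should form at 0 °C before the ketone can enolise.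

**Compound list**
1 | 1-(benzyloxy)-3-bromobenzene | Brc1cccc(OCc2ccccc2)c1 | starting material
2 | pentylmagnesium bromide | CCCCC[Mg]Br | starting material
3 | 1-(benzyloxy)-3-pentylbenzene | CCCCCc1cccc(OCc2ccccc2)c1 | intermediate
4 | 4-(benzyloxy)-1-iodo-2-pentylbenzene | CCCCCc1cc(OCc2ccccc2)ccc1I | intermediate
5 | [4-(benzyloxy)-2-pentylphenyl](hydroxy)(tosyloxy)-λ3-iodane | CCCCCc1cc(OCc2ccccc2)ccc1I(O)OS(=O)(=O)c1ccc(C)cc1 | intermediate (not isolated)
6 | [4-(benzyloxy)-2-pentylphenyl](2,4,6-trimethoxyphenyl)iodonium tosylate | CCCCCc1cc(OCc2ccccc2)ccc1[I+]c1c(OC)cc(OC)cc1OC.Cc1ccc(S(=O)(=O)[O-])cc1 | intermediate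
7 | 1-bromo-3,5-dimethoxybenzene | COc1cc(Br)cc(OC)c1 | starting material
8 | N-[(2-bromo-4,6-dimethoxyphenyl)methylidene]-N-methylmethanaminium dichlorophosphate | COc1cc(Br)c(C=[N+](C)C)c(OC)c1.[O-]P(=O)(Cl)Cl | intermediate (not isolated)
9 | 2-bromo-4,6-dimethoxybenzaldehyde | COc1cc(Br)c(C=O)c(OC)c1 | intermediate
10 | 2-bromo-6-hydroxy-4-methoxybenzaldehyde | COc1cc(O)c(C=O)c(Br)c1 | intermediate
11 | 2-[4-(benzyloxy)-2-pentylphenoxy]-6-bromo-4-methoxybenzaldehyde | CCCCCc1cc(OCc2ccccc2)ccc1Oc1cc(OC)cc(Br)c1C=O | intermediate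
12 | 2-[4-(benzyloxy)-2-pentylphenoxy]-6-bromo-4-methoxybenzoic acid | CCCCCc1cc(OCc2ccccc2)ccc1Oc1cc(OC)cc(Br)c1C(=O)O | intermediate
13 | N-methoxy-N-methylpentanamide | CCCCC(=O)N(C)OC | starting material
14 | lithium 2-[4-(benzyloxy)-2-pentylphenoxy]-6-lithio-4-methoxybenzoate | CCCCCc1cc(OCc2ccccc2)ccc1Oc1cc(OC)cc([Li])c1C(=O)O[Li] | intermediate (not isolated)
15 | 2-[4-(benzyloxy)-2-pentylphenoxy]-4-methoxy-6-pentanoylbenzoic acid | CCCCCc1cc(OCc2ccccc2)ccc1Oc1cc(OC)cc(C(=O)CCCC)c1C(=O)O | intermediate
16 | 2-(4-hydroxy-2-pentylphenoxy)-4-methoxy-6-pentanoylbenzoic acid (key-step precursor) | CCCCCc1cc(O)ccc1Oc1cc(OC)cc(C(=O)CCCC)c1C(=O)O | intermediate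
17 | racemic 7-methoxy-5-pentanoyl-2′-pentyl-4H-spiro[1,3-benzodioxine-2,1′-cyclohexa[2,5]diene]-4,4′-dione | O=C1C=CC2(OC(=O)c3c(C(=O)CCCC)cc(OC)cc3O2)C(CCCCC)=C1 | intermediate (not isolated)
18 | 8-hydroxy-3-methoxy-1-pentanoyl-6-pentyl-11H-dibenzo[b,e][1,4]dioxepin-11-one (depsidone) | CCCCCc1cc(O)cc2OC(=O)c3c(C(=O)CCCC)cc(OC)cc3Oc12 | intermediate
19 | methyl 2-(2,4-dihydroxy-6-pentylphenoxy)-4-methoxy-6-pentanoylbenzoate | CCCCCc1cc(O)cc(O)c1Oc1cc(OC)cc(C(=O)CCCC)c1C(=O)OC | target

**Step count**
Total: 11 steps. Longest linear sequence: 9 steps (steps 1–3 and 6–11, from 1); the ring B branch (steps 4–5) joins at step 6.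

**Steps most likely to fail**

Step 10. The phenoxonium ion may be intercepted by solvent or adventitious water instead of the carboxylate, the mixed ketal may hydrolyse with loss of the ether link, or acid may fragment the dienone instead of shifting the acyloxy group. The fallback uses known chemistry and brings the C6 oxygen in with ring A; it sets out from 10 and rejoins the route at 19. Commercial olivetol (5-pentylresorcinol) is benzylated (BnBr, K2CO3, DMF) to 1,3-bis(benzyloxy)-5-pentylbenzene F1. Iodination (NIS, cat. TFA, MeCN) between the pentyl group and one benzyloxy group gives 1,5-bis(benzyloxy)-2-iodo-3-pentylbenzene F2. Oxidation (mCPBA, TsOH) gives [2,4-bis(benzyloxy)-6-pentylphenyl](hydroxy)(tosyloxy)-λ3-iodane F3 (not isolated), which with trimethoxybenzene gives [2,4-bis(benzyloxy)-6-pentylphenyl](2,4,6-trimethoxyphenyl)iodonium tosylate F4. O-Arylation of 10 (K2CO3, MeCN) should give 2-[2,4-bis(benzyloxy)-6-pentylphenoxy]-6-bromo-4-methoxybenzaldehyde F5, and Pinnick oxidation 2-[2,4-bis(benzyloxy)-6-pentylphenoxy]-6-bromo-4-methoxybenzoic acid F6. n-BuLi gives lithium 2-[2,4-bis(benzyloxy)-6-pentylphenoxy]-6-lithio-4-methoxybenzoate F7 (not isolated), and 13 converts it into 2-[2,4-bis(benzyloxy)-6-pentylphenoxy]-4-methoxy-6-pentanoylbenzoic acid F8. Hydrogenolysis (H2, Pd/C) gives 2-(2,4-dihydroxy-6-pentylphenoxy)-4-methoxy-6-pentanoylbenzoic acid F9, whose carboxylate alone is alkylated by MeI/KHCO3 in DMF to give 19.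

Step 8. Bromine–lithium exchange may be incomplete, the aryllithium may be protonated by the α-protons of the amide, or the lithiated carboxylate may self-condense before it is acylated. The fallback builds the ketone from an alkyne; it sets out from 11 and rejoins at 15. Sonogashira coupling of 11 with 1-pentyne (PdCl2(PPh3)2, CuI, Et3N) gives 2-[4-(benzyloxy)-2-pentylphenoxy]-4-methoxy-6-(pent-1-yn-1-yl)benzaldehyde F10. Pinnick oxidation gives 2-[4-(benzyloxy)-2-pentylphenoxy]-4-methoxy-6-(pent-1-yn-1-yl)benzoic acid F11. DBU-catalysed 5-exo-dig cyclisation (MeCN) gives (Z)-7-[4-(benzyloxy)-2-pentylphenoxy]-3-butylidene-5-methoxy-2-benzofuran-1(3H)-one F12. Aqueous NaOH opens this enol lactone to the keto carboxylate, and acidification gives 15.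

Step 6. Arylation of the weakly nucleophilic, hydrogen-bonded salicylaldehyde phenoxide may be slow, and the ligand-coupling step may transfer the trimethoxyphenyl group instead of the ring A aryl group. The fallback reverses the polarity of the ether formation; it sets out from 4 and rejoins at 11. Copper-catalysed hydroxylation of 4 (CuI, 1,10-phenanthroline, KOH, DMSO–H2O) gives 4-(benzyloxy)-2-pentylphenol F13. Commercial 1-bromo-3-fluoro-5-methoxybenzene is lithiated between the two halogens (LDA, THF, −78 °C) to (2-bromo-6-fluoro-4-methoxyphenyl)lithium F14 (not isolated) and formylated with DMF to 2-bromo-6-fluoro-4-methoxybenzaldehyde F15. SNAr of the phenoxide of F13 on F15 (K2CO3, DMF, 80 °C) displaces the fluoride ortho to the aldehyde and gives 11.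

**Further compounds**
F1 | step 10 | 1,3-bis(benzyloxy)-5-pentylbenzene | CCCCCc1cc(OCc2ccccc2)cc(OCc2ccccc2)c1
F2 | step 10 | 1,5-bis(benzyloxy)-2-iodo-3-pentylbenzene | CCCCCc1cc(OCc2ccccc2)cc(OCc2ccccc2)c1I
F3 | step 10 | [2,4-bis(benzyloxy)-6-pentylphenyl](hydroxy)(tosyloxy)-λ3-iodane | CCCCCc1cc(OCc2ccccc2)cc(OCc2ccccc2)c1I(O)OS(=O)(=O)c1ccc(C)cc1
F4 | step 10 | [2,4-bis(benzyloxy)-6-pentylphenyl](2,4,6-trimethoxyphenyl)iodonium tosylate | CCCCCc1cc(OCc2ccccc2)cc(OCc2ccccc2)c1[I+]c1c(OC)cc(OC)cc1OC.Cc1ccc(S(=O)(=O)[O-])cc1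
F5 | step 10 | 2-[2,4-bis(benzyloxy)-6-pentylphenoxy]-6-bromo-4-methoxybenzaldehyde | CCCCCc1cc(OCc2ccccc2)cc(OCc2ccccc2)c1Oc1cc(OC)cc(Br)c1C=O
F6 | step 10 | 2-[2,4-bis(benzyloxy)-6-pentylphenoxy]-6-bromo-4-methoxybenzoic acid | CCCCCc1cc(OCc2ccccc2)cc(OCc2ccccc2)c1Oc1cc(OC)cc(Br)c1C(=O)O
F7 | step 10 | lithium 2-[2,4-bis(benzyloxy)-6-pentylphenoxy]-6-lithio-4-methoxybenzoate | CCCCCc1cc(OCc2ccccc2)cc(OCc2ccccc2)c1Oc1cc(OC)cc([Li])c1C(=O)O[Li]
F8 | step 10 | 2-[2,4-bis(benzyloxy)-6-pentylphenoxy]-4-methoxy-6-pentanoylbenzoic acid | CCCCCc1cc(OCc2ccccc2)cc(OCc2ccccc2)c1Oc1cc(OC)cc(C(=O)CCCC)c1C(=O)O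
F9 | step 10 | 2-(2,4-dihydroxy-6-pentylphenoxy)-4-methoxy-6-pentanoylbenzoic acid | CCCCCc1cc(O)cc(O)c1Oc1cc(OC)cc(C(=O)CCCC)c1C(=O)O
F10 | step 8 | 2-[4-(benzyloxy)-2-pentylphenoxy]-4-methoxy-6-(pent-1-yn-1-yl)benzaldehyde | CCCC#Cc1cc(OC)cc(Oc2ccc(OCc3ccccc3)cc2CCCCC)c1C=O
F11 | step 8 | 2-[4-(benzyloxy)-2-pentylphenoxy]-4-methoxy-6-(pent-1-yn-1-yl)benzoic acid | CCCC#Cc1cc(OC)cc(Oc2ccc(OCc3ccccc3)cc2CCCCC)c1C(=O)O
F12 | step 8 | (Z)-7-[4-(benzyloxy)-2-pentylphenoxy]-3-butylidene-5-methoxy-2-benzofuran-1(3H)-one | CCC/C=C1\OC(=O)c2c(Oc3ccc(OCc4ccccc4)cc3CCCCC)cc(OC)cc12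
F13 | step 6 | 4-(benzyloxy)-2-pentylphenol | CCCCCc1cc(OCc2ccccc2)ccc1O
F14 | step 6 | (2-bromo-6-fluoro-4-methoxyphenyl)lithium | COc1cc(F)c([Li])c(Br)c1
F15 | step 6 | 2-bromo-6-fluoro-4-methoxybenzaldehyde | COc1cc(F)c(C=O)c(Br)c1
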